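**Plan**

1. Retrosynthesis: the caffeate is cut at the ester C–O bond and at its C=C bond (malonic half ester + 3,4-dihydroxybenzaldehyde); the methylidene is cut back to a cyclopentanone; the cyclopentane bonds C4'–C5' and C2'–C3' are then cut together; last comes the bond from ring carbon C5 to its side chain.
2. Enabling feature: the ester oxygen on C1 of the cyclohexene and the methylidene-bearing cyclopentane carbon C2' are 1,5-related (O–C1–C6–C5–C1'–C2') and on the same face, and C2' is a latent acyl carbon. The two can therefore be tied up as a bridged δ-lactone (2-oxabicyclo[3.3.1]non-7-en-3-one) whose α-carbon is the future quaternary C1'.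
3. Forward: the six-membered carbocycle is bought; its quaternary carbon, the enone and the cis allylic alcohol are installed; side chain and hydroxyl are closed to the temporary lactone; the lactone α-carbon is made quaternary; the cyclopentane is closed by a [3+2] Michael–Dieckmann annulation that opens the lactone again; methylenation and caffeoylation finish.
4. Stereochemistry: C5 from a catalyst-controlled asymmetric conjugate addition; C1 from a catalyst-controlled ketone reduction (only the cis isomer can lactonise); C1' from alkylation of the rigid bicyclic lactone enolate on its convex face. None of the three centres can epimerise afterwards.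
5. Locants: cyclohexene C1 (carbinol) to C6 with C5 quaternary; cyclopentane C1' (quaternary), C2' (methylidene-bearing) to C5'.

Key step: step 9

Assumption: the ligand antipode in step 1 and the (R)-catalyst in step 4 are taken to give the drawn configurations; if the sense of induction is opposite, the mirror-image ligand or catalyst is used.

**Step 1**
Reactants: 1 3-methylcyclohex-2-en-1-one; 2 2-bromoprop-1-ene
Product: 5 (3S)-3-methyl-3-(prop-1-en-2-yl)cyclohexan-1-one, via prop-1-en-2-yllithium 3 (not isolated), via dimethyl(prop-1-en-2-yl)alane 4 (not isolated)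
Conditions: 2, tBuLi (2 equiv), Et2O, −78 °C; Me2AlCl, −78 °C → rt; then 1, Cu(O2CC4H3S) (copper thiophene-2-carboxylate, 10 mol%), (R,R)-N,N-bis(1-phenylethyl)-P,P-diphenylphosphinous amide (11 mol%), Et2O, −30 → −10 °C; 1 M HCl work-up
Reagents that add atoms: none
Why: Copper-catalysed asymmetric conjugate addition of an alkenylalane to a β-methyl cyclohexenone is an established route to all-carbon quaternary centres, and the chiral phosphinamine–copper complex decides which enone face receives the isopropenyl group, so the quaternary centre (C5 of the target) is set under catalyst control.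

**Step 2**
Reactants: 5 (3S)-3-methyl-3-(prop-1-en-2-yl)cyclohexan-1-one
Product: 7 (5S)-2,5-dimethyl-5-(prop-1-en-2-yl)cyclohexan-1-one (both C2 epimers), via lithium enolate 6 (not isolated)
Conditions: LiN(iPr)2, THF, −78 °C; MeI, −78 → 0 °C
Reagents that add atoms: iodomethane, CI
Why: Kinetic enolate alkylation, in which the amide base should remove a proton from the α-methylene remote from the quaternary carbon (the other α-methylene is neopentyl) and the enolate is methylated; the methyl-bearing centre forms without control, which is harmless because it becomes sp2 in step 3.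

**Step 3**
Reactants: 7 (5S)-2,5-dimethyl-5-(prop-1-en-2-yl)cyclohexan-1-one
Product: 9 (5S)-2,5-dimethyl-5-(prop-1-en-2-yl)cyclohex-2-en-1-one, via silyl enol ether 8 (not isolated)
Conditions: Me3SiCl, NaI, Et3N, MeCN, rt; then Pd(OAc)2 (10 mol%), O2 (1 atm), DMSO, rt
Reagents that add atoms: none
Why: Saegusa–Ito oxidation, in which equilibrating silylation should give the more substituted enol ether toward the methyl-bearing α-carbon (the alternative is a neopentyl position) and palladation followed by β-hydride elimination into the ring should deliver the 2-methyl enone, leaving the isolated isopropenyl group alone.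

**Step 4**
Reactants: 9 (5S)-2,5-dimethyl-5-(prop-1-en-2-yl)cyclohex-2-en-1-one
Product: 10 (1S,5S)-2,5-dimethyl-5-(prop-1-en-2-yl)cyclohex-2-en-1-ol
Conditions: (R)-2-methyl-CBS-oxazaborolidine (15 mol%), catecholborane, toluene, −78 °C; aq. NaOH work-up
Reagents that add atoms: none
Why: Corey–Bakshi–Shibata reduction, for which 2-substituted cyclohexenones are privileged substrates: the substituted alkene arm plays the large group, so the (R)-catalyst should deliver hydride to the face that gives the (1S) carbinol (hydroxyl cis to the isopropenyl group) independently of the remote quaternary centre, while catecholborane at −78 °C leaves the alkenes untouched.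

**Step 5**
Reactants: 10 (1S,5S)-2,5-dimethyl-5-(prop-1-en-2-yl)cyclohex-2-en-1-ol
Product: 12 (1S,5S)-5-(1-hydroxypropan-2-yl)-2,5-dimethylcyclohex-2-en-1-ol (both side-chain epimers), via bis-boryl adduct 11 (not isolated)
Conditions: 9-BBN (2.5 equiv), THF, 0 → 50 °C; then NaOH, H2O2, 0 °C → rt
Reagents that add atoms: hydrogen peroxide, OO
Why: Hydroboration–oxidation, in which 9-BBN should add to the 1,1-disubstituted isopropenyl alkene (boron on the terminal carbon) much faster than to the trisubstituted ring alkene, the hydroxyl being borylated first with loss of H2; the new methine centre forms as both epimers and is erased in step 7.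

**Step 6**
Reactants: 12 (1S,5S)-5-(1-hydroxypropan-2-yl)-2,5-dimethylcyclohex-2-en-1-ol
Product: 15 (1S,5S)-4,5,8-trimethyl-2-oxabicyclo[3.3.1]non-7-en-3-one (both C4 epimers), via hydroxy aldehyde 13 (not isolated), via lactol 14 (not isolated)
Conditions: TEMPO (20 mol%), PhI(OAc)2 (2.5 equiv), CH2Cl2, rt
Reagents that add atoms: none
Why: Oxoammonium (TEMPO) oxidative lactonisation, in which the primary alcohol is oxidised selectively to the aldehyde, captured by the cis-1,3 hydroxyl as a bridged lactol and oxidised on to the δ-lactone; only the cis hydroxy aldehyde can close this ring, so trans material (including that from the minor enantiomer of step 1) should stay behind as open-chain compounds.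

**Step 7**
Reactants: 15 (1S,5S)-4,5,8-trimethyl-2-oxabicyclo[3.3.1]non-7-en-3-one
Product: 17 (1S,4R,5S)-4,5,8-trimethyl-4-[(phenylsulfanyl)methyl]-2-oxabicyclo[3.3.1]non-7-en-3-one, via lithium enolate 16 (not isolated)
Conditions: LiN(iPr)2, THF, −78 °C; DMPU, PhSCH2Cl, NaI (10 mol%), −78 → 0 °C
Reagents that add atoms: chloromethyl phenyl sulfide, ClCSc1ccccc1
Why: Alkylation of a δ-lactone enolate, in which the trigonal C4 should be attacked on the convex face beside the one-carbon bridge C9, anti to the pseudo-axial C5–C6 bond of the three-carbon bridge C6–C7=C8 (a staggered, axial-type trajectory, whereas the other face is eclipsed with and shielded by that bridge), which sets the second quaternary centre (C1' of the target) as (4R) next to the existing one.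

**Step 8**
Reactants: 17 (1S,4R,5S)-4,5,8-trimethyl-4-[(phenylsulfanyl)methyl]-2-oxabicyclo[3.3.1]non-7-en-3-one
Product: 19 (1S,4R,5S)-4-[(benzenesulfonyl)methyl]-4,5,8-trimethyl-2-oxabicyclo[3.3.1]non-7-en-3-one, via sulfoxide 18 (not isolated)
Conditions: Oxone (2KHSO5·KHSO4·K2SO4), MeOH/H2O, 0 °C → rt
Reagents that add atoms: potassium peroxymonosulfate, [K+].[O-]S(=O)(=O)OO
Why: Chemoselective sulfide-to-sulfone oxidation with peroxymonosulfate, which without a ketone catalyst should oxidise sulfur far faster than it epoxidises the trisubstituted alkene; no stereocentre is touched.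

**Step 9**
Reactants: 19 (1S,4R,5S)-4-[(benzenesulfonyl)methyl]-4,5,8-trimethyl-2-oxabicyclo[3.3.1]non-7-en-3-one; 20 (ethenesulfonyl)benzene (phenyl vinyl sulfone)
Product: 23 (2R)-3,5-bis(benzenesulfonyl)-2-[(1S,5S)-5-hydroxy-1,4-dimethylcyclohex-3-en-1-yl]-2-methylcyclopentan-1-one (mixture at C3 and C5), via lithiated sulfone 21 (not isolated), via Michael adduct carbanion 22 (not isolated)
Conditions: LiN(iPr)2 (1.1 equiv), THF, −78 °C; 20 (1.05 equiv, slow addition), −78 → 0 °C; aq. NH4Cl
Reagents that add atoms: none
Why: LiN(iPr)2 removes a proton from the only acidic site of 19, the CH2 next to the sulfone (the lactone α-carbon is quaternary), the carbanion adds to the unsubstituted terminus of phenyl vinyl sulfone (bond C5'–C4'), and the α-sulfonyl carbanion so formed attacks the lactone carbonyl (bond C3'–C2'), whose tetrahedral intermediate expels the C1 alkoxide, so the temporary ring opens as the cyclopentanone closes. The closest known reaction type is the tandem Michael addition–Dieckmann acylation of sulfonyl-stabilised carbanions on lactone carbonyls (Hauser–Kraus annulation), used here in a [3+2] sense with the β-sulfonyl lactone as a homoenolate equivalent. The cyclopentane ring closes by 5-exo-trig attack of the carbanion on the carbonyl carbon, helped by the gem-disubstitution at the quaternary carbon. No lasting stereocentre is created: the two sulfonyl-bearing carbons form as mixtures and are cleared in step 10, while C1' (no α-hydrogen), C5 and C1 (its C–O bond is not broken) keep their configuration. The step needs the Michael adduct to cyclise faster than it adds to a second vinyl sulfone or is quenched by proton transfer; the intramolecular five-ring acylation and the irreversible deprotonation of the β-keto sulfone by the released alkoxide should secure this, with slow addition of 20 at low temperature as a further safeguard.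

**Step 10**
Reactants: 23 (2R)-3,5-bis(benzenesulfonyl)-2-[(1S,5S)-5-hydroxy-1,4-dimethylcyclohex-3-en-1-yl]-2-methylcyclopentan-1-one
Product: 24 (2R)-2-[(1S,5S)-5-hydroxy-1,4-dimethylcyclohex-3-en-1-yl]-2-methylcyclopentan-1-one
Conditions: Na(Hg) (6% Na), Na2HPO4, MeOH/THF, −20 → 0 °C
Reagents that add atoms: none
Why: Reductive desulfonylation by electron transfer from sodium amalgam in buffered methanol should cleave both C–S bonds (the α-keto sulfone through its enolate, the secondary alkyl sulfone through a carbanion protonated by methanol), erasing the two uncontrolled centres and leaving the hindered ketone and the alkenes.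

**Step 11**
Reactants: 24 (2R)-2-[(1S,5S)-5-hydroxy-1,4-dimethylcyclohex-3-en-1-yl]-2-methylcyclopentan-1-one
Product: 25 (1S,5S)-2,5-dimethyl-5-[(1S)-1-methyl-2-methylidenecyclopentyl]cyclohex-2-en-1-ol
Conditions: Ph3PCH3Br (4 equiv), KOtBu (4 equiv), toluene, 90 °C
Reagents that add atoms: methyltriphenylphosphonium bromide, C[P+](c1ccccc1)(c1ccccc1)c1ccccc1.[Br-]
Why: Wittig methylenation with excess ylide at elevated temperature, the standard answer to hindered ketones; the α-carbon on one side is quaternary so nothing can epimerise, and the free hydroxyl is carried as its alkoxide (any bridged hemiketal stays in equilibrium with the ketone).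

**Step 12**
Reactants: 25 (1S,5S)-2,5-dimethyl-5-[(1S)-1-methyl-2-methylidenecyclopentyl]cyclohex-2-en-1-ol; 26 2,2-dimethyl-1,3-dioxane-4,6-dione (Meldrum's acid)
Product: 27 3-{[(1S,5S)-2,5-dimethyl-5-[(1S)-1-methyl-2-methylidenecyclopentyl]cyclohex-2-en-1-yl]oxy}-3-oxopropanoic acid
Conditions: toluene, 90 °C
Reagents that add atoms: none
Why: Ring-opening acylation of the secondary allylic alcohol by Meldrum's acid with loss of acetone should give the malonic half ester without breaking the C1–O bond, so the carbinol configuration is retained and no protecting group is needed.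

**Step 13**
Reactants: 27 3-{[(1S,5S)-2,5-dimethyl-5-[(1S)-1-methyl-2-methylidenecyclopentyl]cyclohex-2-en-1-yl]oxy}-3-oxopropanoic acid; 28 3,4-dihydroxybenzaldehyde
Product: 29 (1S,5S)-2,5-dimethyl-5-[(1S)-1-methyl-2-methylidenecyclopentyl]cyclohex-2-en-1-yl (2E)-3-(3,4-dihydroxyphenyl)prop-2-enoate
Conditions: pyridine, piperidine (10 mol%), 50 °C
Reagents that add atoms: none
Why: Knoevenagel–Doebner condensation, in which amine-catalysed condensation of the malonic half ester with the aldehyde followed by decarboxylation should give the (E)-cinnamate under thermodynamic control while tolerating the free catechol, so the caffeate is installed without protecting groups.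

**Compound list**

1 | 3-methylcyclohex-2-en-1-one | CC1=CC(=O)CCC1 | starting material
2 | 2-bromoprop-1-ene | CC(Br)=C | starting material
3 | prop-1-en-2-yllithium | [Li]C(C)=C | intermediate
4 | dimethyl(prop-1-en-2-yl)alane | C[Al](C)C(C)=C | intermediate
5 | (3S)-3-methyl-3-(prop-1-en-2-yl)cyclohexan-1-one | C=C(C)[C@@]1(C)CCCC(=O)C1 | intermediate
6 | lithium (5S)-5-methyl-5-(prop-1-en-2-yl)cyclohex-1-en-1-olate | C=C(C)[C@@]1(C)CCC=C([O-])C1.[Li+] | intermediate
7 | (5S)-2,5-dimethyl-5-(prop-1-en-2-yl)cyclohexan-1-one (both C2 epimers) | C=C(C)[C@@]1(C)CCC(C)C(=O)C1 | intermediate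
8 | trimethyl{[(5S)-2,5-dimethyl-5-(prop-1-en-2-yl)cyclohex-1-en-1-yl]oxy}silane | C=C(C)[C@@]1(C)CCC(C)=C(O[Si](C)(C)C)C1 | intermediate
9 | (5S)-2,5-dimethyl-5-(prop-1-en-2-yl)cyclohex-2-en-1-one | C=C(C)[C@@]1(C)CC=C(C)C(=O)C1 | intermediate
10 | (1S,5S)-2,5-dimethyl-5-(prop-1-en-2-yl)cyclohex-2-en-1-ol | C=C(C)[C@@]1(C)CC=C(C)[C@@H](O)C1 | intermediate
11 | 9-{2-[(1S,5S)-5-(9-borabicyclo[3.3.1]nonan-9-yloxy)-1,4-dimethylcyclohex-3-en-1-yl]propyl}-9-borabicyclo[3.3.1]nonane | CC(CB2C3CCCC2CCC3)[C@@]1(C)CC=C(C)[C@@H](OB2C3CCCC2CCC3)C1 | intermediate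
12 | (1S,5S)-5-(1-hydroxypropan-2-yl)-2,5-dimethylcyclohex-2-en-1-ol (both side-chain epimers) | CC(CO)[C@@]1(C)CC=C(C)[C@@H](O)C1 | intermediate
13 | 2-[(1S,5S)-5-hydroxy-1,4-dimethylcyclohex-3-en-1-yl]propanal | CC(C=O)[C@@]1(C)CC=C(C)[C@@H](O)C1 | intermediate
14 | (1S,5S)-4,5,8-trimethyl-2-oxabicyclo[3.3.1]non-7-en-3-ol | CC1C(O)O[C@H]2C[C@]1(C)CC=C2C | intermediate
15 | (1S,5S)-4,5,8-trimethyl-2-oxabicyclo[3.3.1]non-7-en-3-one (both C4 epimers) | CC1C(=O)O[C@H]2C[C@]1(C)CC=C2C | intermediate
16 | lithium (1S,5S)-4,5,8-trimethyl-2-oxabicyclo[3.3.1]nona-3,7-dien-3-olate | CC1=C([O-])O[C@H]2C[C@]1(C)CC=C2C.[Li+] | intermediate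
17 | (1S,4R,5S)-4,5,8-trimethyl-4-[(phenylsulfanyl)methyl]-2-oxabicyclo[3.3.1]non-7-en-3-one | C[C@]1(CSc3ccccc3)C(=O)O[C@H]2C[C@]1(C)CC=C2C | intermediate
18 | (1S,4R,5S)-4-[(benzenesulfinyl)methyl]-4,5,8-trimethyl-2-oxabicyclo[3.3.1]non-7-en-3-one | C[C@]1(CS(=O)c3ccccc3)C(=O)O[C@H]2C[C@]1(C)CC=C2C | intermediate
19 | (1S,4R,5S)-4-[(benzenesulfonyl)methyl]-4,5,8-trimethyl-2-oxabicyclo[3.3.1]non-7-en-3-one | C[C@]1(CS(=O)(=O)c3ccccc3)C(=O)O[C@H]2C[C@]1(C)CC=C2C | intermediate
20 | (ethenesulfonyl)benzene (phenyl vinyl sulfone) | C=CS(=O)(=O)c1ccccc1 | starting material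
21 | lithium (benzenesulfonyl)[(1S,4R,5S)-4,5,8-trimethyl-3-oxo-2-oxabicyclo[3.3.1]non-7-en-4-yl]methanide | C[C@]1([CH-]S(=O)(=O)c3ccccc3)C(=O)O[C@H]2C[C@]1(C)CC=C2C.[Li+] | intermediate
22 | lithium 1,3-bis(benzenesulfonyl)-3-[(1S,4R,5S)-4,5,8-trimethyl-3-oxo-2-oxabicyclo[3.3.1]non-7-en-4-yl]propan-1-ide | C[C@]1(C(C[CH-]S(=O)(=O)c4ccccc4)S(=O)(=O)c3ccccc3)C(=O)O[C@H]2C[C@]1(C)CC=C2C.[Li+] | intermediate
23 | (2R)-3,5-bis(benzenesulfonyl)-2-[(1S,5S)-5-hydroxy-1,4-dimethylcyclohex-3-en-1-yl]-2-methylcyclopentan-1-one (mixture at C3 and C5) | O=C1C(S(=O)(=O)c2ccccc2)CC(S(=O)(=O)c2ccccc2)[C@]1(C)[C@@]1(C)CC=C(C)[C@@H](O)C1 | intermediate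
24 | (2R)-2-[(1S,5S)-5-hydroxy-1,4-dimethylcyclohex-3-en-1-yl]-2-methylcyclopentan-1-one | O=C1CCC[C@]1(C)[C@@]1(C)CC=C(C)[C@@H](O)C1 | intermediate
25 | (1S,5S)-2,5-dimethyl-5-[(1S)-1-methyl-2-methylidenecyclopentyl]cyclohex-2-en-1-ol | C=C1CCC[C@]1(C)[C@@]1(C)CC=C(C)[C@@H](O)C1 | intermediate
26 | 2,2-dimethyl-1,3-dioxane-4,6-dione (Meldrum's acid) | CC1(C)OC(=O)CC(=O)O1 | starting material
27 | 3-{[(1S,5S)-2,5-dimethyl-5-[(1S)-1-methyl-2-methylidenecyclopentyl]cyclohex-2-en-1-yl]oxy}-3-oxopropanoic acid | C=C1CCC[C@]1(C)[C@@]1(C)CC=C(C)[C@@H](OC(=O)CC(=O)O)C1 | intermediate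
28 | 3,4-dihydroxybenzaldehyde | O=Cc1ccc(O)c(O)c1 | starting material
29 | (1S,5S)-2,5-dimethyl-5-[(1S)-1-methyl-2-methylidenecyclopentyl]cyclohex-2-en-1-yl (2E)-3-(3,4-dihydroxyphenyl)prop-2-enoate | C=C1CCC[C@]1(C)[C@@]1(C)CC=C(C)[C@@H](OC(=O)/C=C/c2ccc(O)c(O)c2)C1 | target

**Step count and risks**

Total step count: 13. Longest linear sequence: 13 steps (1 to 29); 2, 20, 26 and 28 enter directly.

Steps most likely to fail:

Step 9. The carbanions may oligomerise the vinyl sulfone, or proton transfer may stop the cascade at the open-chain Michael adduct. The fallback sets out from 15 and builds the same ring by a radical C–C bond formation followed by a separate acylation. Enolate alkylation of 15 with CH2I2 (LiN(iPr)2, THF, −78 °C) on the same convex face would give the iodomethyl lactone F1. A tin hydride-mediated Giese addition of the derived primary radical to methyl acrylate (Bu3SnH, AIBN, benzene, 80 °C) would give the ester F2. Dieckmann cyclisation onto the lactone carbonyl (KOtBu, THF) would open the lactone and give the β-keto ester F3. Krapcho decarboxylation (LiCl, wet DMSO, 140 °C) would bring the route back at 24.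

Step 7. The electrophile may enter from the concave face of the bicyclic enolate and give the wrong configuration at the new quaternary carbon. The fallback sets out from 15 and reverses the order in which the two substituents arrive, so that the group entering last is the methyl. Selenenylation (LiN(iPr)2; PhSeBr) would give the α-phenylselanyl lactone F4. Oxidation with H2O2 and syn-elimination, possible only toward the methyl group, would give the α-methylidene lactone F5. Conjugate addition of lithium benzenethiolate would generate the lithium enolate F6, which would be methylated in the same flask with MeI; this places the methyl on the face that the sulfur electrophile took in step 7 and comes back at 17. It corrects a reversed facial preference, not a weak one.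

Step 10. The ketone may be over-reduced, or cleavage of the unactivated secondary sulfone may be incomplete. The fallback sets out from 23 and removes the two sulfones at different stages. Al(Hg) in wet THF would cleave only the α-keto sulfone and give the mono-sulfone ketone F7. Wittig methylenation as in step 11 would give the methylidene sulfone F8. With no ketone left in the molecule, Mg in MeOH would cleave the remaining sulfone and come back at 25.

**Further compounds**

F1 | step 9 | (1S,4R,5S)-4-(iodomethyl)-4,5,8-trimethyl-2-oxabicyclo[3.3.1]non-7-en-3-one | C[C@]1(CI)C(=O)O[C@H]2C[C@]1(C)CC=C2C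
F2 | step 9 | methyl 4-[(1S,4R,5S)-4,5,8-trimethyl-3-oxo-2-oxabicyclo[3.3.1]non-7-en-4-yl]butanoate | C[C@]1(CCCC(=O)OC)C(=O)O[C@H]2C[C@]1(C)CC=C2C
F3 | step 9 | methyl (3R)-3-[(1S,5S)-5-hydroxy-1,4-dimethylcyclohex-3-en-1-yl]-3-methyl-2-oxocyclopentane-1-carboxylate (both C1 epimers) | O=C1C(C(=O)OC)CC[C@]1(C)[C@@]1(C)CC=C(C)[C@@H](O)C1
F4 | step 7 | (1S,5S)-4,5,8-trimethyl-4-(phenylselanyl)-2-oxabicyclo[3.3.1]non-7-en-3-one (C4 epimers) | CC1([Se]c3ccccc3)C(=O)O[C@H]2C[C@]1(C)CC=C2C
F5 | step 7 | (1S,5S)-5,8-dimethyl-4-methylidene-2-oxabicyclo[3.3.1]non-7-en-3-one | C=C1C(=O)O[C@H]2C[C@]1(C)CC=C2C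
F6 | step 7 | lithium (1S,5S)-5,8-dimethyl-4-[(phenylsulfanyl)methyl]-2-oxabicyclo[3.3.1]nona-3,7-dien-3-olate | C(Sc3ccccc3)C1=C([O-])O[C@H]2C[C@]1(C)CC=C2C.[Li+]
F7 | step 10 | (2R)-3-(benzenesulfonyl)-2-[(1S,5S)-5-hydroxy-1,4-dimethylcyclohex-3-en-1-yl]-2-methylcyclopentan-1-one (C3 epimers) | O=C1CCC(S(=O)(=O)c2ccccc2)[C@]1(C)[C@@]1(C)CC=C(C)[C@@H](O)C1
F8 | step 10 | (1S,5S)-5-[(1S)-2-(benzenesulfonyl)-1-methyl-5-methylidenecyclopentyl]-2,5-dimethylcyclohex-2-en-1-ol (epimers at the sulfonyl carbon) | C=C1CCC(S(=O)(=O)c2ccccc2)[C@]1(C)[C@@]1(C)CC=C(C)[C@@H](O)C1
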